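**Conventions.** Ring A is the central arene carrying both furan oxygens; ring B is the dioxygenated arene of the seven-membered ring. Furan 1 (C2, C3) is the dihydrofuran fused to the seven-membered ring; furan 2 (C2′, C3′) is the other one. C10 is the methine bearing the 2,4-dioxygenated aryl group and C11 the ring CH2 (dibenzo[a,d][7]annulene numbering, in which C3 of furan 1 is C5). The target 26 is 2S,3S (furan 1, trans), 10S, 2′R,3′R (furan 2, trans).

**Assumption.** In the reagent-controlled steps 5 and 8 the enantiomer of catalyst or ligand written is the one taken to deliver the drawn configuration; each is available in both mirror-image forms and the antipode is used if its sense proves opposite. The sulfide for step 16 is also available in both forms.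

## The problem

Compound 26 is a stilbenoid trimer in which ring A, substituted at five of six positions, is fused to two trans-2-aryl-2,3-dihydrofurans. Through C3 of furan 1 and the C11 methylene, ring A is also part of a seven-membered ring that is completed by ring B and the C10 methine. There are five stereocentres: the C2/C3 pair (2S,3S), C10 (S) and the C2′/C3′ pair (2′R,3′R). C3 can set C2, because closure of the C2–O bond through a benzylic cation gives the trans furan. C10 and C3 lie 1,4 to each other across a flexible ring, so neither controls the other reliably. The C2′/C3′ pair is remote from all the rest, so both of these relationships need external control. Eight phenols must be masked and released at the end, the two ring A oxygens must stay distinct from them, the benzylic C2–O bonds ionise under acid, and C3 is epimerisable or lost by dehydration to a benzofuran whenever it is alpha to a carbonyl. The enabling feature is C3 itself: it is bonded to a ring B carbon, to the ring A carbon ortho to a phenolic oxygen and to one further carbon (C2), which is the substitution pattern of branched attack by a phenol ortho carbon on an aryl-substituted allyl electrophile.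

## Retrosynthesis

**Deprotection.** All eight phenols of 26 are carried as methyl ethers in 25, so only O–CH3 bonds are cut last. One uniform, small protecting group keeps every arene compatible with organometallic, acidic and oxidative steps. The forward step must cleave eight ethers without opening the two benzylic ethers.

**Furan 2.** In 25 the O–C2′ and C2′–C3′ bonds are cut, a (4+1) disconnection to the ortho-quinone methide precursor 21 and the chiral benzylsulfonium salt 24. Against a stepwise aldehyde/cation closure, this sets both centres in one step and lets the sulfide, not the remote stereocentres, decide the absolute sense. Sulfone 21 goes back through benzhydrol 20 to salicylaldehyde 18 and the aryl Grignard reagent 19, and 18 to phenol 17 by ortho-formylation. The forward reactions must formylate the ring A carbon flanked by the phenol and C11, and must give the trans furan on one face.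

**Furan 1.** In 17 the C2–O bond is cut to triol 16 (closure through the 4-methoxybenzyl cation, trans to the C3 substituent), and the C2–aryl bond to lactol 14 and Grignard reagent 15. Lactol 14 is the masked aldehyde from cleavage of the vinyl group of 13. This uses C3 to set C2 and needs no protection of ring A, since the aldehyde is held as a hemiacetal by the neighbouring phenol.

**Seven-membered ring (key cut).** In 13 the ring A–C5 bond is cut, giving the resorcinol-tethered cinnamyl carbonate 12. Cutting here, and not at C10–C11 or ring B–C5, removes a ring and a stereocentre at once and leaves a nucleophile with two equivalent reactive positions. It also leaves an electrophile that ionises at only one site. The forward reaction must be branched-selective, C-selective and face-selective.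

**Allyl electrophile.** Carbonate 12 comes from styrene 11 by cross-metathesis with an allyl carbonate partner, and 11 from aryl chloride 9 by vinylation and ester cleavage. This is two steps instead of a Heck/reduction/acylation sequence, and it tolerates the free resorcinol, so no late phenol deprotection is needed beside the carbonate.

**C10 methine.** Triarylethane 9 is cut at the C10–H bond to the geometrically pure triarylethene 8, whose alkene geometry, not the difference between the two geminal aryl groups, is what the hydrogenation catalyst reads. Alkene 8 is cut at the C10–aryl bond to enol triflate 6 and boronic acid 7, and 6 comes from ketone 5. The ketone is cut at the ring B–carbonyl bond to chloroarene 3 and acid 2, the bis-pivalate of the commercial acid 1. Ring B enters as a π-nucleophile at its most activated carbon because that carbon ends up flanked by two ortho substituents, which no organometallic route tolerates well. Chlorine is the ring B placeholder, since it is inert in the alkenyl triflate coupling and the hydrogenation.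

## Roads not taken

**Alternative 1:** Furan 2 would be made first, by a squaramide-catalysed Friedel–Crafts/O-alkylation annulation of the resorcinol ester A2 with the bromonitroalkene A3, giving the trans-2-nitro-3-aryl-dihydrobenzofuran A1. The cut is ring A–C3′ plus O–C2′.
- Merits: cheap materials, one organocatalytic step, and C3′ set early on a small molecule. In this respect it is better than the late reagent-controlled annulation of the chosen plan.
- Weak points: C2′ carries a nitro group where the 4-hydroxyphenyl group is needed, and 2-nitro-dihydrobenzofurans lose nitrous acid easily to give benzofurans, which would erase C3′. The nucleophile A2 can also react between its two hydroxyls.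
- What remains: the seven-membered ring, C3 and C10 would still have to be built on A1, with only a remote stereo pair as guide.
- Comparison: the chosen plan gives up early control of furan 2 and in exchange sets the central ring and C3 by catalysis.

**Alternative 2:** Ring B would be made last, by a photochemical vinylketene/alkyne benzannulation of an unsaturated diazo ketone on a preformed cycloheptene with the siloxyalkyne A5, giving the resorcinol monosilyl ether A4. Four C–C bonds of ring B are formed.
- Merits: regiocontrolled arene construction, differentiated ring B oxygens, and no need to form bonds next to a doubly ortho-substituted arene. The last point is a real advantage over the chosen route to C10.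
- Weak points: differentiated ring B oxygens are of no use for 26. The diazo ketone must already carry furan 1, C3 and C10 on a non-aromatic seven-membered ring, where both centres sit alpha to the reacting π-system and can epimerise or eliminate. The precursor is long to make.
- Comparison: the chosen plan buys ring B as a commercial arene and accepts the steric problem at C10.

**Alternative 3:** An arylpalladium bromide (divalent palladium) formed at ring B would activate an alkyne on ring A. The phenol would add anti (5-endo-dig) and reductive elimination would join ring B to C3, giving the benzofuran-fused dibenzocycloheptane A6.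
- Merits: two bonds and two rings in one step from a Sonogashira-derived precursor. It is shorter to the tetracycle than the chosen plan.
- Weak points: A6 is an aromatic benzofuran, so C2 and C3 are erased and must be reinstalled by reducing a fully substituted, tetra-aryl-type double bond to the trans isomer with the correct sense relative to C10. Catalytic hydrogenation would give cis and no reagent control is available. The anti-oxypalladation geometry is also strained when the aryl group is tethered.
- Comparison: the chosen plan is longer to the same ring system but creates C3 directly as a catalyst-controlled stereocentre and lets it set C2.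

Key step: step 8

## Route

Step 1
Reactants: 1 2-(3,5-dihydroxyphenyl)acetic acid
Product: 2 2-[3,5-bis(2,2-dimethylpropanoyloxy)phenyl]acetic acid
Conditions: PivCl (2.3 equiv), aq NaOH, THF, 0 °C; then HCl to pH 2
Reagents that add atoms: pivaloyl chloride, CC(C)(C)C(=O)Cl
Why: Schotten–Baumann acylation of the two phenoxides, any mixed anhydride at the carboxylate being hydrolysed on work-up; the acyloxy groups make ring A too electron-poor to compete as a nucleophile in step 2.

Step 2
Reactants: 2 2-[3,5-bis(2,2-dimethylpropanoyloxy)phenyl]acetic acid; 3 1-chloro-3,5-dimethoxybenzene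
Product: 5 5-[2-(2-chloro-4,6-dimethoxyphenyl)-2-oxoethyl]-1,3-phenylene bis(2,2-dimethylpropanoate), via acid chloride 4 (not isolated)
Conditions: (COCl)2, DMF (cat.), CH2Cl2, 0 °C to rt, evaporate; then 3, SnCl4, CH2Cl2, −10 to 0 °C
Reagents that add atoms: none
Why: Friedel–Crafts acylation at C2 of 3, ortho and para to the two methoxy groups, the site at which 1-halo-3,5-dimethoxybenzenes are formylated; the mild Lewis acid avoids demethylation ortho to the new ketone.

Step 3
Reactants: 5 5-[2-(2-chloro-4,6-dimethoxyphenyl)-2-oxoethyl]-1,3-phenylene bis(2,2-dimethylpropanoate)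
Product: 6 (Z)-1-(2-chloro-4,6-dimethoxyphenyl)-2-[3,5-bis(2,2-dimethylpropanoyloxy)phenyl]ethenyl trifluoromethanesulfonate
Conditions: KN(SiMe3)2, THF, −78 °C; PhNTf2, −78 to 0 °C
Reagents that add atoms: N-phenylbis(trifluoromethanesulfonimide), O=S(=O)(N(c1ccccc1)S(=O)(=O)C(F)(F)F)C(F)(F)F
Why: Enolate O-sulfonylation; the benzylic ketone enolises to the Z enolate (ring A aryl trans to the bulky ring B), so one alkene isomer is expected, and the hindered pivalates survive the cold base.

Step 4
Reactants: 6 (Z)-enol triflate; 7 (2,4-dimethoxyphenyl)boronic acid
Product: 8 5-[(E)-2-(2-chloro-4,6-dimethoxyphenyl)-2-(2,4-dimethoxyphenyl)ethenyl]-1,3-phenylene bis(2,2-dimethylpropanoate)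
Conditions: Pd(PPh3)4 (5 mol %), K3PO4 hydrate, dioxane, 80 °C
Reagents that add atoms: none
Why: Suzuki–Miyaura coupling of an alkenyl triflate with retention of geometry; zerovalent palladium with triphenylphosphine inserts into the alkenyl C–O bond but not into the aryl chloride.

Step 5
Reactants: 8 (E)-triarylethene
Product: 9 5-[(2S)-2-(2-chloro-4,6-dimethoxyphenyl)-2-(2,4-dimethoxyphenyl)ethyl]-1,3-phenylene bis(2,2-dimethylpropanoate)
Conditions: [Ir(cod)((S)-tBu-PHOX)]BArF (2 mol %), H2 (50 bar), CH2Cl2, 25 °C
Reagents that add atoms: none
Why: Iridium N,P-ligand asymmetric hydrogenation of a trisubstituted triaryl alkene, in which the catalyst distinguishes the alkene faces by the E geometry and not by the two geminal aryl groups; this sets 10S, and the aryl chloride and esters are inert to the cationic catalyst.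

Step 6
Reactants: 9 (S)-triarylethane chloride
Product: 11 5-[(2S)-2-(2,4-dimethoxyphenyl)-2-(2-ethenyl-4,6-dimethoxyphenyl)ethyl]benzene-1,3-diol, via vinyl bis-pivalate 10 (not isolated)
Conditions: Pd(OAc)2 (3 mol %), SPhos (6 mol %), CH2=CHBF3K, K2CO3, dioxane/H2O 10:1, 90 °C; then MeOH, 60 °C
Reagents that add atoms: potassium vinyltrifluoroborate, C=C[B-](F)(F)F.[K+]
Why: Suzuki–Miyaura vinylation of an ortho-substituted aryl chloride with a dialkylbiarylphosphine catalyst, followed in the same flask by carbonate-mediated methanolysis of the two aryl esters; the methine is not acidic enough to epimerise.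

Step 7
Reactants: 11 vinyl resorcinol
Product: 12 (2E)-3-{2-[(1S)-2-(3,5-dihydroxyphenyl)-1-(2,4-dimethoxyphenyl)ethyl]-3,5-dimethoxyphenyl}prop-2-en-1-yl methyl carbonate
Conditions: second-generation Hoveyda–Grubbs catalyst RuCl2(H2IMes)(=CH-C6H4-2-O-i-Pr) (5 mol %), allyl methyl carbonate (5 equiv), CH2Cl2, 40 °C
Reagents that add atoms: allyl methyl carbonate, C=CCOC(=O)OC
Why: Olefin cross-metathesis of a styrene with an excess of a terminal allylic carbonate gives the E cinnamyl carbonate with loss of ethene; free phenols are tolerated, so the carbonate is installed without any phenol protection.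

Step 8
Reactants: 12 resorcinol-tethered cinnamyl methyl carbonate
Product: 13 (5S,10S)-10-(2,4-dimethoxyphenyl)-5-ethenyl-7,9-dimethoxy-10,11-dihydro-5H-dibenzo[a,d][7]annulene-2,4-diol
Conditions: [Ir(cod)Cl]2 (2.5 mol %), (Sa,S,S)-O,O′-(1,1′-binaphthalene-2,2′-diyl) N,N-bis(1-phenylethyl)phosphoramidite (5 mol %), pre-activated with n-PrNH2 (THF, 50 °C, then evaporated); Li2CO3 (1 equiv), THF (0.02 M), 50 °C
Reagents that add atoms: none
Why: The cyclometalated phosphoramidite complex of monovalent iridium ionises the cinnamyl carbonate of 12 to an allyl complex of trivalent iridium, releasing CO2 and methoxide. The lithium phenoxide of ring A then attacks through the ring carbon ortho to the tether (ortho to one oxygen, para to the other) at the aryl-substituted allyl terminus, anti to the metal, and tautomerisation restores the resorcinol. The closest known reaction type is the iridium-catalysed enantioselective intramolecular Friedel–Crafts-type allylic alkylation of phenols, established for five- and six-membered benzo-fused rings with a vinyl-bearing stereocentre. The seven-membered ring closes in a 7-exo mode with respect to the allyl unit, the vinyl group staying outside the ring. The new stereocentre C5 is set by the catalyst, which leaves one face of the allyl complex open to the nucleophile; the ligand antipode is chosen so that this face gives 5S, with the vinyl group anti to the aryl group on the existing 10S methine, expected to be the matched and less strained arrangement. Branched over linear attack is the intrinsic preference of iridium and the only mode that gives a seven- and not a nine-membered ring; oxygen attack would likewise need a nine-membered ring and is disfavoured by the lithium counter-ion; site selectivity on ring A is secured by the symmetry of the 5-substituted resorcinol, whose position between the hydroxyls cannot reach the allyl unit. High dilution suppresses intermolecular allylation.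

Step 9
Reactants: 13 vinyl diol
Product: 14 lactol (2-hydroxy-2,3-dihydrofuran formed between the C4 oxygen and the former vinyl CH on C5; 3S, 10S, both anomers; C2 phenol free)
Conditions: OsO4 (2 mol %), NaIO4 (4 equiv), 2,6-lutidine, dioxane/H2O 3:1, rt
Reagents that add atoms: osmium tetroxide, O=[Os](=O)(=O)=O, reoxidised by sodium periodate, [Na+].[O-]I(=O)(=O)=O
Why: Lemieux–Johnson cleavage of the only alkene; the resulting α,α-diaryl aldehyde is trapped at once as the five-membered hemiacetal by the ortho phenol, which keeps the epimerisable C3 out of the enolisable open form, and the lutidine buffer prevents acid-induced dehydration to a benzofuran.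

Step 10
Reactants: 14 lactol; 15 4-methoxyphenylmagnesium bromide
Product: 16 (5S,10S)-10-(2,4-dimethoxyphenyl)-5-[hydroxy(4-methoxyphenyl)methyl]-7,9-dimethoxy-10,11-dihydro-5H-dibenzo[a,d][7]annulene-2,4-diol (both carbinol epimers)
Conditions: 15 (4 equiv), THF, −20 to 0 °C; aq NH4Cl
Reagents that add atoms: none
Why: Grignard addition to a lactol, which opens to the magnesium phenoxide aldehyde after deprotonation and is arylated faster than it enolises; the carbinol configuration is irrelevant because it is ionised in step 11.

Step 11
Reactants: 16 triol
Product: 17 furan 1 phenol: tetracycle with trans-(2S,3S)-2-(4-methoxyphenyl)-2,3-dihydrofuran on ring A, 10S 2,4-dimethoxyphenyl methine, dimethoxy ring B and one free ring A phenol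
Conditions: TsOH·H2O (10 mol %), CH2Cl2, 0 °C
Reagents that add atoms: none
Why: Acid-catalysed SN1 cyclodehydration: the 4-methoxybenzyl cation is captured by the only phenol that can form a five-membered ring, and the aryl group takes the face opposite to ring B on C3, giving the trans furan (2S from 3S).

Step 12
Reactants: 17 furan 1 phenol
Product: 18 salicylaldehyde: 17 with a formyl group on the ring A carbon between the phenol and C11
Conditions: MgCl2, Et3N, (CH2O)n, MeCN, 80 °C
Reagents that add atoms: paraformaldehyde (as formaldehyde), C=O
Why: Casnati–Skattebøl ortho-formylation through the magnesium phenoxide touches only the phenol-bearing ring; of its two ortho carbons the one para to the furan oxygen is the more nucleophilic, as in 3-alkoxyphenols, which are formylated para to the alkoxy group.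

Step 13
Reactants: 18 salicylaldehyde; 19 3,5-dimethoxyphenylmagnesium bromide
Product: 20 benzhydrol: 17 with a hydroxy(3,5-dimethoxyphenyl)methyl group at the formylated carbon (both epimers)
Conditions: 19 (3 equiv), THF, −40 to 0 °C; aq NH4Cl
Reagents that add atoms: none
Why: Aryl Grignard addition to a salicylaldehyde, the first equivalent being spent on the phenol; there are no enolisable positions and the carbinol centre is lost in the next two steps.

Step 14
Reactants: 20 benzhydrol
Product: 21 sulfone: 17 with a (3,5-dimethoxyphenyl)(4-methylbenzenesulfonyl)methyl group at the same carbon (both epimers)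
Conditions: p-TolSO2H (2 equiv), CH2Cl2, rt
Reagents that add atoms: 4-methylbenzenesulfinic acid, Cc1ccc(S(=O)O)cc1
Why: The ortho-hydroxy, para-alkoxy benzhydrol ionises under the mild acidity of the sulfinic acid and is trapped at sulfur, giving the standard base-labile precursor of an ortho-quinone methide.

Step 15
Reactants: 22 4,7,7-trimethyl-6-thiabicyclo[3.2.1]octane (isothiocineole); 23 (4-methoxyphenyl)methanol
Product: 24 6-(4-methoxybenzyl)-4,7,7-trimethyl-6-thiabicyclo[3.2.1]octan-6-ium tetrafluoroborate (benzyl group on the exo face of sulfur)
Conditions: HBF4·OEt2, CH2Cl2, 0 °C to rt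
Reagents that add atoms: tetrafluoroboric acid, [H+].F[B-](F)(F)F
Why: S-alkylation of the sulfide by the acid-generated 4-methoxybenzyl cation, the usual route to electron-rich benzylsulfonium salts; alkylation occurs on the exposed lone pair, giving one diastereomer at sulfur.

Step 16
Reactants: 21 sulfone; 24 chiral benzylsulfonium salt (enantiomer chosen for the configuration of 25)
Product: 25 octa-O-methyl ether of 26 (2S,3S,10S,2′R,3′R)
Conditions: 24 (1.5 equiv), Cs2CO3 (3 equiv), CH2Cl2/MeCN, −20 °C to rt
Reagents that add atoms: none
Why: Base eliminates sulfinate from the phenoxide of 21 to give the ortho-quinone methide, the sulfonium benzylide adds to its exocyclic carbon and the phenoxide displaces the sulfide with inversion (5-exo-tet), a (4+1) annulation known to give trans-2,3-dihydrobenzofurans; the chiral sulfide exposes one face of the ylide carbon and so fixes C2′, and the trans preference then fixes C3′.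

Step 17
Reactants: 25 octamethyl ether
Product: 26 CNP0154047.3 (target)
Conditions: BBr3 (16 equiv), CH2Cl2, −78 to 0 °C; MeOH quench
Reagents that add atoms: none
Why: Lewis-acid cleavage of aryl methyl ethers, the usual final step for stilbenoid oligomers; kept cold so that the benzylic ring ethers, which give the trans furans again on reclosure, are not degraded.

## Compound list

1 | 2-(3,5-dihydroxyphenyl)acetic acid | OC(=O)Cc1cc(O)cc(O)c1 | starting material
2 | 2-[3,5-bis(2,2-dimethylpropanoyloxy)phenyl]acetic acid | CC(C)(C)C(=O)Oc1cc(CC(=O)O)cc(OC(=O)C(C)(C)C)c1 | intermediate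
3 | 1-chloro-3,5-dimethoxybenzene | COc1cc(Cl)cc(OC)c1 | starting material
4 | 2-[3,5-bis(2,2-dimethylpropanoyloxy)phenyl]acetyl chloride | CC(C)(C)C(=O)Oc1cc(CC(=O)Cl)cc(OC(=O)C(C)(C)C)c1 | intermediate (not isolated)
5 | 5-[2-(2-chloro-4,6-dimethoxyphenyl)-2-oxoethyl]-1,3-phenylene bis(2,2-dimethylpropanoate) | COc1cc(Cl)c(C(=O)Cc2cc(OC(=O)C(C)(C)C)cc(OC(=O)C(C)(C)C)c2)c(OC)c1 | intermediate
6 | (Z)-1-(2-chloro-4,6-dimethoxyphenyl)-2-[3,5-bis(2,2-dimethylpropanoyloxy)phenyl]ethenyl trifluoromethanesulfonate | COc1cc(Cl)c(/C(OS(=O)(=O)C(F)(F)F)=C/c2cc(OC(=O)C(C)(C)C)cc(OC(=O)C(C)(C)C)c2)c(OC)c1 | intermediate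
7 | (2,4-dimethoxyphenyl)boronic acid | COc1ccc(B(O)O)c(OC)c1 | starting material
8 | 5-[(E)-2-(2-chloro-4,6-dimethoxyphenyl)-2-(2,4-dimethoxyphenyl)ethenyl]-1,3-phenylene bis(2,2-dimethylpropanoate) | COc1ccc(/C(=C\c2cc(OC(=O)C(C)(C)C)cc(OC(=O)C(C)(C)C)c2)c2c(Cl)cc(OC)cc2OC)c(OC)c1 | intermediate
9 | 5-[(2S)-2-(2-chloro-4,6-dimethoxyphenyl)-2-(2,4-dimethoxyphenyl)ethyl]-1,3-phenylene bis(2,2-dimethylpropanoate) | CC(C)(C)C(=O)Oc1cc(C[C@@H](c2ccc(OC)cc2OC)c2c(Cl)cc(OC)cc2OC)cc(OC(=O)C(C)(C)C)c1 | intermediate
10 | 5-[(2S)-2-(2,4-dimethoxyphenyl)-2-(2-ethenyl-4,6-dimethoxyphenyl)ethyl]-1,3-phenylene bis(2,2-dimethylpropanoate) | CC(C)(C)C(=O)Oc1cc(C[C@@H](c2ccc(OC)cc2OC)c2c(C=C)cc(OC)cc2OC)cc(OC(=O)C(C)(C)C)c1 | intermediate (not isolated)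
11 | 5-[(2S)-2-(2,4-dimethoxyphenyl)-2-(2-ethenyl-4,6-dimethoxyphenyl)ethyl]benzene-1,3-diol | Oc1cc(O)cc(C[C@@H](c2ccc(OC)cc2OC)c2c(C=C)cc(OC)cc2OC)c1 | intermediate
12 | (2E)-3-{2-[(1S)-2-(3,5-dihydroxyphenyl)-1-(2,4-dimethoxyphenyl)ethyl]-3,5-dimethoxyphenyl}prop-2-en-1-yl methyl carbonate | Oc1cc(O)cc(C[C@@H](c2ccc(OC)cc2OC)c2c(/C=C/COC(=O)OC)cc(OC)cc2OC)c1 | intermediate (key-step precursor)
13 | (5S,10S)-10-(2,4-dimethoxyphenyl)-5-ethenyl-7,9-dimethoxy-10,11-dihydro-5H-dibenzo[a,d][7]annulene-2,4-diol | Oc1cc(O)cc2c1[C@@H](C=C)c1cc(OC)cc(OC)c1[C@H](c1ccc(OC)cc1OC)C2 | intermediate (key-step product)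
14 | lactol of the C5 aldehyde of 13 (2-hydroxy-2,3-dihydrofuran closed by the C4 oxygen; 3S, 10S; both anomers) | OC1Oc2cc(O)cc3c2[C@@H]1c1cc(OC)cc(OC)c1[C@H](c1ccc(OC)cc1OC)C3 | intermediate
15 | 4-methoxyphenylmagnesium bromide | COc1ccc([Mg]Br)cc1 | starting material
16 | (5S,10S)-10-(2,4-dimethoxyphenyl)-5-[hydroxy(4-methoxyphenyl)methyl]-7,9-dimethoxy-10,11-dihydro-5H-dibenzo[a,d][7]annulene-2,4-diol (both carbinol epimers) | COc1ccc(C(O)[C@H]2c3cc(OC)cc(OC)c3[C@H](c3ccc(OC)cc3OC)Cc3cc(O)cc(O)c32)cc1 | intermediate
17 | furan 1 phenol (trans-2S,3S furan 1 with 4-methoxyphenyl, 10S methine, dimethoxy ring B, one free ring A phenol) | COc1ccc([C@H]2Oc3cc(O)cc4c3[C@@H]2c2cc(OC)cc(OC)c2[C@H](c2ccc(OC)cc2OC)C4)cc1 | intermediate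
18 | 17 with a formyl group on ring A between the phenol and C11 | COc1ccc([C@H]2Oc3cc(O)c(C=O)c4c3[C@@H]2c2cc(OC)cc(OC)c2[C@H](c2ccc(OC)cc2OC)C4)cc1 | intermediate
19 | 3,5-dimethoxyphenylmagnesium bromide | COc1cc([Mg]Br)cc(OC)c1 | starting material
20 | 17 with a hydroxy(3,5-dimethoxyphenyl)methyl group at that carbon (both epimers) | COc1ccc([C@H]2Oc3cc(O)c(C(O)c5cc(OC)cc(OC)c5)c4c3[C@@H]2c2cc(OC)cc(OC)c2[C@H](c2ccc(OC)cc2OC)C4)cc1 | intermediate
21 | 17 with a (3,5-dimethoxyphenyl)(4-methylbenzenesulfonyl)methyl group at that carbon (both epimers) | COc1ccc([C@H]2Oc3cc(O)c(C(c5cc(OC)cc(OC)c5)S(=O)(=O)c5ccc(C)cc5)c4c3[C@@H]2c2cc(OC)cc(OC)c2[C@H](c2ccc(OC)cc2OC)C4)cc1 | intermediate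
22 | 4,7,7-trimethyl-6-thiabicyclo[3.2.1]octane (isothiocineole; structures 22 and 24 do not show its hand) | CC1CCC2CC1SC2(C)C | starting material
23 | (4-methoxyphenyl)methanol | COc1ccc(CO)cc1 | starting material
24 | exo-6-(4-methoxybenzyl)-4,7,7-trimethyl-6-thiabicyclo[3.2.1]octan-6-ium tetrafluoroborate | CC1CCC2CC1[S+](Cc1ccc(OC)cc1)C2(C)C.F[B-](F)(F)F | intermediate
25 | octa-O-methyl ether of 26 (2S,3S,10S,2′R,3′R) | COc1ccc([C@H]2Oc3cc4c(c5c3[C@@H]2c2cc(OC)cc(OC)c2[C@H](c2ccc(OC)cc2OC)C5)[C@@H](c2cc(OC)cc(OC)c2)[C@H](c2ccc(OC)cc2)O4)cc1 | intermediate
26 | CNP0154047.3 (2S,3S,10S,2′R,3′R) | Oc1ccc([C@H]2Oc3cc4c(c5c3[C@@H]2c2cc(O)cc(O)c2[C@H](c2ccc(O)cc2O)C5)[C@@H](c2cc(O)cc(O)c2)[C@H](c2ccc(O)cc2)O4)cc1 | target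

**Total step count:** 17. **Longest linear sequence:** 16 steps (steps 1–14, 16, 17 from 1); step 15 is a one-step side branch.

## Least certain steps and fallbacks

**Step 8 (key step).** The most likely failure is slow closure of the seven-membered ring, a size not yet documented for phenol nucleophiles in this reaction. Intermolecular allylation (at oxygen or carbon) and oligomerisation would then take over. A second failure would be a mismatch between the catalyst's facial preference and the conformational demand of the 10S methine, which would erode the diastereoselectivity. The fallback drops metal catalysis: carbonate 12 is ionised with Sc(OTf)3 (5 mol %, MeNO2, 0 °C) in an acid-catalysed intramolecular Friedel–Crafts allylation. The same ring size argument directs attack to the benzylic terminus, the 10S methine alone decides the face, and 13 is separated from its C5 epimer before continuing at step 9.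

**Step 5.** The alkene of 8 carries three ortho substituents on its geminal aryl groups, so it may not bind to iridium. Acid formed from the iridium hydride may also isomerise the alkene, which would lower the enantiomeric purity because the catalyst reads the geometry. The fallback starts from 8: ionic hydrogenation (Et3SiH, CF3CO2H, CH2Cl2), which is insensitive to hindrance because it runs through the stabilised diarylmethyl cation, gives the racemic triarylethane F1. Resolution by preparative chromatography on a chiral stationary phase then returns the route to 9.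

**Step 9.** Periodate may oxidise the free resorcinol, and the lactol may lose water to a benzofuran or open and enolise on handling, with loss of the C3 configuration. The fallback starts from 13. The phenols are acetylated (Ac2O, pyridine) to the diacetate F2 and the vinyl group is ozonised (O3, CH2Cl2/MeOH, −78 °C; Me2S) to the aldehyde F3. F3 is treated at once with an excess of 15, which arylates the aldehyde and removes both acetates, rejoining the route at 16.

**Step 12.** Formylation may go to the ring A carbon between the two oxygens, or give a mixture, because the wanted position is the more hindered of the two ortho carbons. The fallback starts from 17 and replaces the chelation-directed step by an acid-mediated three-component electrophilic substitution with 3,5-dimethoxybenzaldehyde and 4-methylbenzenesulfinic acid. This reaction type favours the position para to the ether oxygen and avoids the one between two oxygens, and it gives 21 directly, bypassing 18 and 20.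

**Step 16.** The electron-rich benzylide may decompose or act only as a base, the quinone methide may dimerise, and the facial preference of the ylide may be opposed by the seven-membered ring, lowering the selectivity at C2′/C3′. The fallback starts from 20 and uses a catalyst-controlled carbene C–H insertion:
- The phenol is alkylated (4-methoxybenzyl chloride, K2CO3, DMF) to the ether F4.
- The carbinol is oxidised (MnO2) to the ketone F5 and converted (N2H4·H2O, AcOH, EtOH, 80 °C) to the hydrazone F6.
- Oxidation (MnO2) gives the diazo compound F7, which is used without isolation.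
- Rh2(R-PTAD)4, dirhodium tetrakis[(R)-(1-adamantyl)(phthalimido)acetate], inserts the carbene into the benzylic ether C–H bond to give the cis-dihydrofuran F8, with C3′ set by the catalyst.
- Acid (CF3CO2H, CH2Cl2) equilibrates C2′ through the benzylic cation to the trans isomer 25.

**Step 17.** BBr3 may open the benzylic C2–O and C2′–O bonds, followed by Friedel–Crafts capture of the cations by neighbouring arenes, or may cleave the eight ethers incompletely. The fallback starts from 25 and uses nucleophilic demethylation with EtSNa in DMF at 130 °C. This is an SN2 attack at the methyl groups under basic conditions that never generates an oxonium ion at the ring oxygens, and it gives 26.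

## Further compounds

F0 | step 8 | none | none
F1 | step 5 | racemic 5-[2-(2-chloro-4,6-dimethoxyphenyl)-2-(2,4-dimethoxyphenyl)ethyl]-1,3-phenylene bis(2,2-dimethylpropanoate) | CC(C)(C)C(=O)Oc1cc(CC(c2ccc(OC)cc2OC)c2c(Cl)cc(OC)cc2OC)cc(OC(=O)C(C)(C)C)c1
F2 | step 9 | (5S,10S)-10-(2,4-dimethoxyphenyl)-5-ethenyl-7,9-dimethoxy-10,11-dihydro-5H-dibenzo[a,d][7]annulene-2,4-diyl diacetate | CC(=O)Oc1cc(OC(C)=O)cc2c1[C@@H](C=C)c1cc(OC)cc(OC)c1[C@H](c1ccc(OC)cc1OC)C2
F3 | step 9 | (5S,10S)-10-(2,4-dimethoxyphenyl)-5-formyl-7,9-dimethoxy-10,11-dihydro-5H-dibenzo[a,d][7]annulene-2,4-diyl diacetate | CC(=O)Oc1cc(OC(C)=O)cc2c1[C@@H](C=O)c1cc(OC)cc(OC)c1[C@H](c1ccc(OC)cc1OC)C2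
F0 | step 12 | none | none
F4 | step 16 | 4-methoxybenzyl ether of the phenol of 20 (carbinol free, both epimers) | COc1ccc([C@H]2Oc3cc(OCc6ccc(OC)cc6)c(C(O)c5cc(OC)cc(OC)c5)c4c3[C@@H]2c2cc(OC)cc(OC)c2[C@H](c2ccc(OC)cc2OC)C4)cc1
F5 | step 16 | diaryl ketone from F4 | COc1ccc([C@H]2Oc3cc(OCc6ccc(OC)cc6)c(C(=O)c5cc(OC)cc(OC)c5)c4c3[C@@H]2c2cc(OC)cc(OC)c2[C@H](c2ccc(OC)cc2OC)C4)cc1
F6 | step 16 | hydrazone of F5 | COc1ccc([C@H]2Oc3cc(OCc6ccc(OC)cc6)c(C(=NN)c5cc(OC)cc(OC)c5)c4c3[C@@H]2c2cc(OC)cc(OC)c2[C@H](c2ccc(OC)cc2OC)C4)cc1
F7 | step 16 | diaryldiazomethane from F6 | COc1ccc([C@H]2Oc3cc(OCc6ccc(OC)cc6)c(C(=[N+]=[N-])c5cc(OC)cc(OC)c5)c4c3[C@@H]2c2cc(OC)cc(OC)c2[C@H](c2ccc(OC)cc2OC)C4)cc1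
F8 | step 16 | C2′ epimer of 25 (cis furan 2, 2′S,3′R) | COc1ccc([C@H]2Oc3cc4c(c5c3[C@@H]2c2cc(OC)cc(OC)c2[C@H](c2ccc(OC)cc2OC)C5)[C@@H](c2cc(OC)cc(OC)c2)[C@@H](c2ccc(OC)cc2)O4)cc1
F0 | step 17 | none | none
A1 | alternative 1 | methyl 2-[trans-3-(3,5-dimethoxyphenyl)-6-hydroxy-2-nitro-2,3-dihydrobenzofuran-4-yl]acetate | COC(=O)Cc1cc(O)cc2c1[C@@H](c1cc(OC)cc(OC)c1)[C@H]([N+](=O)[O-])O2
A2 | alternative 1 | methyl 2-(3,5-dihydroxyphenyl)acetate | COC(=O)Cc1cc(O)cc(O)c1
A3 | alternative 1 | (Z)-1-(2-bromo-2-nitroethenyl)-3,5-dimethoxybenzene | COc1cc(/C=C(\Br)[N+](=O)[O-])cc(OC)c1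
A4 | alternative 2 | tetracyclic resorcinol monosilyl ether | COc1ccc([C@H]2Oc3cc(OCc4ccccc4)cc4c3[C@@H]2c2cc(O[Si](C(C)C)(C(C)C)C(C)C)cc(O)c2[C@H](c2ccc(OC)cc2OC)C4)cc1
A5 | alternative 2 | (triisopropylsiloxy)acetylene | C#CO[Si](C(C)C)(C(C)C)C(C)C
A6 | alternative 3 | benzofuran-fused dibenzocycloheptane | COc1ccc(-c2oc3cc(OCc4ccccc4)cc4c3c2-c2cc(OC)cc(OC)c2[C@H](c2ccc(OC)cc2OC)C4)cc1
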